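**Retrosynthetic overview**
- The target is the 1,4-di-O-angelate of a trans-fused hydroazulene triol. The last step is twofold angeloylation of the secondary hydroxyls at C1 and C4; the C3 carbinol comes from isopropyl addition to a C3 ketone.
- The five-membered ring is bought as an enantiopure 4-oxygenated cyclopentenone. The seven-membered ring is closed second, by ring-closing metathesis at C6=C7.
- Key disconnection: C8–C8a and C3a–C4 are made in one operation on the enone C3(=O)–C3a=C8a(CH3). A silicon-tethered allyl group is transferred to C8a, and the resulting enolate adds at C3a to 3-methylbut-3-enal.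
- Enabling feature: in the five-membered ring the C1–O bond and the C8a–C8 bond are cis on adjacent carbons, so the C1 oxygen can carry C8 and deliver it to the quaternary C8a. O–C3 and O–C4 are 1,3 across C3a (aldol retron), and C3/C3a/C8a form the matching enone.
- Absolute configuration comes from the C1 carbinol of (S)-4-silyloxycyclopentenone and is relayed to C8a, C3a, C4 and C3.

Key step: step 6

Remark: atom numbers in the text follow the azulene numbering of the target (C1 and C4 carry the angelates, C3 the tertiary hydroxyl, C3a and C8a are the ring-fusion carbons, C6=C7 is the ring alkene); (S)-4-(tert-butyldimethylsilyloxy)cyclopent-2-en-1-one is assumed to be purchasable in enantiopure form.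

**Route**

Step 1
Reactants: 1 (S)-4-(tert-butyldimethylsilyloxy)cyclopent-2-en-1-one
Product: 2 tert-butyl(dimethyl){[(1S,2S)-2-methyl-4-[(trimethylsilyl)oxy]cyclopent-3-en-1-yl]oxy}silane
Conditions: MeMgBr, CuBr·SMe2 (5 mol %), TMSCl, THF, −78 °C; Et3N, cold aq. NaHCO3
Reagents that add atoms: methylmagnesium bromide C[Mg]Br; chlorotrimethylsilane C[Si](C)(C)Cl
Why: Copper-catalysed conjugate addition of the Grignard reagent with TMSCl trapping should give the regiodefined silyl enol ether; methyl enters anti to the silyloxy group (this centre is erased in step 2).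

Step 2
Reactants: 2 tert-butyl(dimethyl){[(1S,2S)-2-methyl-4-[(trimethylsilyl)oxy]cyclopent-3-en-1-yl]oxy}silane
Product: 3 (S)-4-(tert-butyldimethylsilyloxy)-3-methylcyclopent-2-en-1-one
Conditions: Pd(OAc)2 (10 mol %), O2 (1 atm), DMSO, 25 °C
Reagents that add atoms: none
Why: Saegusa–Ito oxidation (palladium enolate, β-hydride elimination, zerovalent palladium reoxidised by O2) should restore the enone with methyl now on the β-carbon and leave the carbinol centre untouched.

Step 3
Reactants: 3 (S)-4-(tert-butyldimethylsilyloxy)-3-methylcyclopent-2-en-1-one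
Product: 4 (S)-4-hydroxy-3-methylcyclopent-2-en-1-one
Conditions: HF (48% aq.), MeCN, 0 °C
Reagents that add atoms: none
Why: Acidic fluoride cleavage of the silyl ether avoids the base-induced β-elimination to which 4-oxygenated cyclopentenones are prone.

Step 4
Reactants: 4 (S)-4-hydroxy-3-methylcyclopent-2-en-1-one
Product: 5 (S)-3-methyl-4-{[dimethyl(prop-2-en-1-yl)silyl]oxy}cyclopent-2-en-1-one
Conditions: allyl(chloro)dimethylsilane, imidazole, CH2Cl2, 0 °C
Reagents that add atoms: allyl(chloro)dimethylsilane C=CC[Si](C)(C)Cl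
Why: Imidazole-mediated O-silylation of the secondary alcohol installs the allylsilane whose allyl group becomes C8 and C7, with silicon as its tether.

Step 5
Reactants: 6 3-methylbut-3-en-1-ol
Product: 7 3-methylbut-3-enal (used at once as a cold CH2Cl2 solution)
Conditions: Dess–Martin periodinane, NaHCO3, CH2Cl2, 0 °C; cold filtration through silica
Reagents that add atoms: none
Why: Dess–Martin oxidation under buffered, neutral conditions should give the β,γ-unsaturated aldehyde without migration of the double bond into conjugation.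

Step 6
Reactants: 5 (S)-3-methyl-4-{[dimethyl(prop-2-en-1-yl)silyl]oxy}cyclopent-2-en-1-one; 7 3-methylbut-3-enal
Product: 10 (2S,3R,4S)-4-hydroxy-2-[(1S)-1-hydroxy-3-methylbut-3-en-1-yl]-3-methyl-3-(prop-2-en-1-yl)cyclopentan-1-one, via titanium enolate 8 (not isolated), via titanium aldolate 9 (not isolated)
Conditions: TiCl4 (1.1 equiv), CH2Cl2 (0.01 M), −78 °C; then 7 (1.5 equiv), −78 °C; 1 M HCl, THF, 0 °C
Reagents that add atoms: titanium tetrachloride Cl[Ti](Cl)(Cl)Cl (its atoms stay only in 8 and 9)
Why: Proposed new method: TiCl4 binds the enone carbonyl of 5 and the terminal carbon of the silicon-bound allyl group attacks the β-carbon (C8a) through a seven-membered cyclic transition state (syn-SE2', chloride taking over silicon), after which the trichlorotitanium enolate 8 adds to aldehyde 7 at C3a and acidic work-up removes silicon; the closest known reaction types are the Hosomi–Sakurai conjugate allylation with aldol capture of the titanium enolate and the Lewis-acid-induced intramolecular allyl transfer from allylsilyl ethers to carbonyl carbons, which has not been shown for an enone β-carbon next to the carbinol centre. No ring is closed in this step (the silacycle exists only in the transition state; ring closure follows in step 7). C8a (quaternary) is controlled by the tether, which can reach it only from the face of the C1–O bond, so allyl ends cis to that oxygen; C3a is controlled by C8a and C1, the aldehyde entering opposite to the allyl group and the silyloxy group (2,3-trans); C4 is controlled by the closed Zimmerman–Traxler chair of the cyclic (E)-enolate, which gives the anti aldol (4S). The step needs intramolecular instead of bimolecular (anti-selective) allyl transfer and conjugate instead of carbonyl attack; the short O–Si–CH2 tether, which cannot reach the carbonyl carbon, and high dilution secure both.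

Step 7
Reactants: 10 (2S,3R,4S)-4-hydroxy-2-[(1S)-1-hydroxy-3-methylbut-3-en-1-yl]-3-methyl-3-(prop-2-en-1-yl)cyclopentan-1-one
Product: 11 (1S,3aS,4S,8aR)-1,4-dihydroxy-6,8a-dimethyl-2,3a,4,5,8,8a-hexahydroazulen-3(1H)-one (numbering as in the target)
Conditions: second-generation Grubbs catalyst (5 mol %), CH2Cl2 (2 mM), 40 °C
Reagents that add atoms: none
Why: Ring-closing metathesis of a monosubstituted and a 1,1-disubstituted alkene held trans on adjacent ring carbons should close the trans-fused cycloheptene; the ring size enforces the Z trisubstituted C6=C7 bond.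

Step 8
Reactants: 11 (1S,3aS,4S,8aR)-1,4-dihydroxy-6,8a-dimethyl-2,3a,4,5,8,8a-hexahydroazulen-3(1H)-one
Product: 12 (1S,3R,3aS,4S,8aR)-6,8a-dimethyl-3-(propan-2-yl)-1,2,3,3a,4,5,8,8a-octahydroazulene-1,3,4-triol
Conditions: i-PrMgCl (4 equiv), CeCl3 (anhydrous, 4 equiv), THF, −78 to −40 °C; aq. NH4Cl
Reagents that add atoms: isopropylmagnesium chloride CC(C)[Mg]Cl
Why: Organocerium (Imamoto) 1,2-addition suppresses enolisation, reduction and retro-aldol cleavage of the β-hydroxy ketone; the reagent should enter C3 from the face of H-3a, opposite to the C4 branch on the adjacent carbon and to the axial C8a methyl group, which places the new hydroxyl cis to C4.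

Step 9
Reactants: 12 (1S,3R,3aS,4S,8aR)-6,8a-dimethyl-3-(propan-2-yl)-1,2,3,3a,4,5,8,8a-octahydroazulene-1,3,4-triol
Product: 13 (1S,3R,3aS,4S,8aR)-3-hydroxy-6,8a-dimethyl-3-(propan-2-yl)-1,2,3,3a,4,5,8,8a-octahydroazulene-1,4-diyl bis[(2Z)-2-methylbut-2-enoate]
Conditions: angelic acid, 2,4,6-trichlorobenzoyl chloride, Et3N, toluene, 25 °C; then 12, 80 °C
Reagents that add atoms: angelic acid [(2Z)-2-methylbut-2-enoic acid] C/C=C(/C)C(=O)O
Why: Yamaguchi-type acylation through the mixed anhydride of angelic acid, run without a nucleophilic amine catalyst, should esterify both secondary hydroxyls without Z to E isomerisation and leave the hindered tertiary hydroxyl free.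

**Compound list**

1 | (S)-4-(tert-butyldimethylsilyloxy)cyclopent-2-en-1-one | O=C1C=C[C@@H](O[Si](C)(C)C(C)(C)C)C1 | starting material
2 | tert-butyl(dimethyl){[(1S,2S)-2-methyl-4-[(trimethylsilyl)oxy]cyclopent-3-en-1-yl]oxy}silane | C[Si](C)(C)OC1=C[C@H](C)[C@@H](O[Si](C)(C)C(C)(C)C)C1 | intermediate
3 | (S)-4-(tert-butyldimethylsilyloxy)-3-methylcyclopent-2-en-1-one | O=C1C=C(C)[C@@H](O[Si](C)(C)C(C)(C)C)C1 | intermediate
4 | (S)-4-hydroxy-3-methylcyclopent-2-en-1-one | O=C1C=C(C)[C@@H](O)C1 | intermediate
5 | (S)-3-methyl-4-{[dimethyl(prop-2-en-1-yl)silyl]oxy}cyclopent-2-en-1-one | O=C1C=C(C)[C@@H](O[Si](C)(C)CC=C)C1 | intermediate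
6 | 3-methylbut-3-en-1-ol | CC(=C)CCO | starting material
7 | 3-methylbut-3-enal | CC(=C)CC=O | intermediate
8 | trichloro({(3R,4S)-4-{[chloro(dimethyl)silyl]oxy}-3-methyl-3-(prop-2-en-1-yl)cyclopent-1-en-1-yl}oxy)titanium (titanium enolate, not isolated) | Cl[Ti](Cl)(Cl)OC1=C[C@@](C)(CC=C)[C@@H](O[Si](C)(C)Cl)C1 | intermediate
9 | trichloro{[(1S)-1-[(1S,2R,3S)-3-{[chloro(dimethyl)silyl]oxy}-2-methyl-5-oxo-2-(prop-2-en-1-yl)cyclopentyl]-3-methylbut-3-en-1-yl]oxy}titanium (titanium aldolate, not isolated) | Cl[Ti](Cl)(Cl)O[C@@H](CC(C)=C)[C@H]1C(=O)C[C@H](O[Si](C)(C)Cl)[C@]1(C)CC=C | intermediate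
10 | (2S,3R,4S)-4-hydroxy-2-[(1S)-1-hydroxy-3-methylbut-3-en-1-yl]-3-methyl-3-(prop-2-en-1-yl)cyclopentan-1-one | O[C@@H](CC(C)=C)[C@H]1C(=O)C[C@H](O)[C@]1(C)CC=C | intermediate
11 | (1S,3aS,4S,8aR)-1,4-dihydroxy-6,8a-dimethyl-2,3a,4,5,8,8a-hexahydroazulen-3(1H)-one | O[C@H]1CC(C)=CC[C@@]2(C)[C@@H](O)CC(=O)[C@H]12 | intermediate
12 | (1S,3R,3aS,4S,8aR)-6,8a-dimethyl-3-(propan-2-yl)-1,2,3,3a,4,5,8,8a-octahydroazulene-1,3,4-triol | O[C@H]1CC(C)=CC[C@@]2(C)[C@@H](O)C[C@@](O)(C(C)C)[C@H]12 | intermediate
13 | (1S,3R,3aS,4S,8aR)-3-hydroxy-6,8a-dimethyl-3-(propan-2-yl)-1,2,3,3a,4,5,8,8a-octahydroazulene-1,4-diyl bis[(2Z)-2-methylbut-2-enoate] | C/C=C(/C)C(=O)O[C@H]1CC(C)=CC[C@@]2(C)[C@@H](OC(=O)/C(C)=C\C)C[C@@](O)(C(C)C)[C@H]12 | target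

**Step count and risks**

Total step count: 9. Longest linear sequence: 8 steps (steps 1–4 and 6–9; step 5 prepares the aldehyde on a side branch).

Steps most likely to fail:

1. Step 6 (Proposed new method). The allyl group may be transferred between molecules after TiCl4 cleaves the Si–O bond, which would lose the syn facial course, or the reaction may stop at desilylation; the aldol may also show low simple selectivity at C4. The fallback uses known chemistry, sets out from 4 and returns at 12. Mitsunobu inversion of 4 with acetic acid (PPh3, diisopropyl azodicarboxylate) should give (1R)-2-methyl-4-oxocyclopent-2-en-1-yl acetate F1. Intermolecular Hosomi–Sakurai addition of allyltrimethylsilane (TiCl4, CH2Cl2, −78 °C) enters anti to the acetoxy group and so gives the same configuration at C8a; aldol capture of the titanium enolate by 7 should give (1R,2R,3S)-3-[(1S)-1-hydroxy-3-methylbut-3-en-1-yl]-2-methyl-4-oxo-2-(prop-2-en-1-yl)cyclopentyl acetate F2, from which any C3a epimer would be separated. Ring-closing metathesis should give (1R,3aS,4S,8aR)-4-hydroxy-6,8a-dimethyl-3-oxo-1,2,3,3a,4,5,8,8a-octahydroazulen-1-yl acetate F3. Excess i-PrMgCl/CeCl3 adds to the ketone and removes the acetate to give the C1 epimer of 12, (1R,3R,3aS,4S,8aR)-6,8a-dimethyl-3-(propan-2-yl)-1,2,3,3a,4,5,8,8a-octahydroazulene-1,3,4-triol F4. Dess–Martin oxidation of both secondary hydroxyls should give (3R,3aR,8aR)-3-hydroxy-6,8a-dimethyl-3-(propan-2-yl)-2,3,3a,5,8,8a-hexahydroazulene-1,4-dione F5. Me4NBH(OAc)3 (AcOH, MeCN, −20 °C) then reduces both ketones by hydride delivery from the tertiary C3 hydroxyl, each anti to it, and should give 12. The same oxidation and directed reduction would also correct a wrong C4 configuration from the main key step.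

2. Step 8. The addition may show poor facial selectivity at C3, or the basic reagent may cause retro-aldol cleavage or enolisation of the β-hydroxy ketone. The fallback sets out from 10 and returns at 12 by changing the order of events. The i-PrMgCl/CeCl3 addition is run on monocyclic 10, where the C2 side chain is the only α-substituent and its hydroxyl can chelate, to give (1R,2S,3R,4S)-2-[(1S)-1-hydroxy-3-methylbut-3-en-1-yl]-3-methyl-1-(propan-2-yl)-3-(prop-2-en-1-yl)cyclopentane-1,4-diol F6. Ring-closing metathesis (second-generation Grubbs catalyst) of F6 should then give 12.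

3. Step 9. The angelate may isomerise to the tiglate (Z to E) during acylation, and the neopentylic C1 hydroxyl may acylate sluggishly. The fallback sets out from 12 and returns at 13 by building the Z double bonds on the esters. Esterification of both secondary hydroxyls with 2-[bis(2,2,2-trifluoroethoxy)phosphoryl]propanoic acid (DCC, DMAP, CH2Cl2) should give (1S,3R,3aS,4S,8aR)-3-hydroxy-6,8a-dimethyl-3-(propan-2-yl)-1,2,3,3a,4,5,8,8a-octahydroazulene-1,4-diyl bis{2-[bis(2,2,2-trifluoroethoxy)phosphoryl]propanoate} F7. Still–Gennari olefination with acetaldehyde (KN(SiMe3)2, 18-crown-6, THF, −78 °C) should then give 13.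

Further compounds
F1 | step 6 | (1R)-2-methyl-4-oxocyclopent-2-en-1-yl acetate | O=C1C=C(C)[C@H](OC(C)=O)C1
F2 | step 6 | (1R,2R,3S)-3-[(1S)-1-hydroxy-3-methylbut-3-en-1-yl]-2-methyl-4-oxo-2-(prop-2-en-1-yl)cyclopentyl acetate | O[C@@H](CC(C)=C)[C@H]1C(=O)C[C@@H](OC(C)=O)[C@]1(C)CC=C
F3 | step 6 | (1R,3aS,4S,8aR)-4-hydroxy-6,8a-dimethyl-3-oxo-1,2,3,3a,4,5,8,8a-octahydroazulen-1-yl acetate | O[C@H]1CC(C)=CC[C@@]2(C)[C@H](OC(C)=O)CC(=O)[C@H]12
F4 | step 6 | (1R,3R,3aS,4S,8aR)-6,8a-dimethyl-3-(propan-2-yl)-1,2,3,3a,4,5,8,8a-octahydroazulene-1,3,4-triol | O[C@H]1CC(C)=CC[C@@]2(C)[C@H](O)C[C@@](O)(C(C)C)[C@H]12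
F5 | step 6 | (3R,3aR,8aR)-3-hydroxy-6,8a-dimethyl-3-(propan-2-yl)-2,3,3a,5,8,8a-hexahydroazulene-1,4-dione | O=C1CC(C)=CC[C@@]2(C)C(=O)C[C@@](O)(C(C)C)[C@H]12
F6 | step 8 | (1R,2S,3R,4S)-2-[(1S)-1-hydroxy-3-methylbut-3-en-1-yl]-3-methyl-1-(propan-2-yl)-3-(prop-2-en-1-yl)cyclopentane-1,4-diol | O[C@@H](CC(C)=C)[C@H]1[C@](O)(C(C)C)C[C@H](O)[C@]1(C)CC=C
F7 | step 9 | (1S,3R,3aS,4S,8aR)-3-hydroxy-6,8a-dimethyl-3-(propan-2-yl)-1,2,3,3a,4,5,8,8a-octahydroazulene-1,4-diyl bis{2-[bis(2,2,2-trifluoroethoxy)phosphoryl]propanoate} | CC(C(=O)O[C@H]1CC(C)=CC[C@@]2(C)[C@@H](OC(=O)C(C)P(=O)(OCC(F)(F)F)OCC(F)(F)F)C[C@@](O)(C(C)C)[C@H]12)P(=O)(OCC(F)(F)F)OCC(F)(F)F
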